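## The problem

Penicanesin D 21 is a pentasubstituted benzene (ring A: C1' bearing the methylene C7, C2' an acetyl, C3' and C4' free hydroxyls, C5' a methoxyl, C6' hydrogen) joined through C7 to C3 of a 4-hydroxy-2-pyrone (ring B), whose C6 carries a 2-hydroxypropyl chain C1''–C3''. The only stereocentre, C2'' (S), is remote from every other substituent, so nothing in the molecule can control it and it controls nothing; it has to come from a catalyst, a reagent or the chiral pool. Ring A poses a regiochemical problem: five contiguous substituents, an acetyl wedged between C7 and a hydroxyl, and only one of three neighbouring oxygens methylated. Several groups are fragile: the catechol oxidises in base and air, the 4-hydroxypyrone is an acidic O/C-ambident nucleophile whose lactone opens with hard nucleophiles, the carbinol β to C6 can eliminate or undergo retro-aldol cleavage in strong base, and the aryl methyl ketone is enolisable and sits ortho to the benzylic carbon. Two features make a short plan possible. First, C2'' is β to C6 and C1''–C6–C5–C4 is an acetoacetyl unit, that is, the γ-methyl, C6, C5 and C4 of 2,2,6-trimethyl-1,3-dioxin-4-one, whose dienolate is a vinylogous aldol donor and whose ring is a latent acylketene. Second, C3 is the carbon acid of a cyclic 1,3-dicarbonyl and C7 has the oxidation level of a benzaldehyde carbon, while the 3',4',5'-trioxygenation of ring A is symmetric about C4' until the acetyl is in place.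

## Retrosynthesis

**21 from 19 (two O–CH3 bonds at C3' and C4', and the O–Si bond).** The catechol and the carbinol are unmasked last. Carrying ring A as the trimethyl ether 19 keeps the oxidisable catechol hidden and lets the acetyl direct which two methyl ethers fall. The forward reaction must cleave the ether ortho to the ketone and its neighbour, spare the C5' methoxyl and leave the pyrone alone. Benzyl or acetal protection would need an unsymmetrical catechol aldehyde and would reopen the C2'/C6' question.

**19 from 12 and 17 (C3–C7).** Cutting the methylene link at the pyrone side gives the pyrone 12 as a carbon acid and the benzaldehyde 17 as the electrophile. A reductive alkylation joins them under nearly neutral conditions and gives C-alkylation only, whereas a benzylic halide would give O/C mixtures. Cutting at the aryl side would need an aryl metal next to the acetyl. Bringing the benzyl group in during pyrone formation would need an ester enolate equivalent that cannot coexist with the methyl ketone. The precursors are a 3-unsubstituted pyrone and an aldehyde made in two steps; the forward step must favour hydride transfer over addition of a second pyrone.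

**17 from 14 and 15, and 14 from 13 (aryl–acetyl bond, then C–Br).** The acetyl comes from the acetyl-anion equivalent 15 by cross-coupling at the bromide 14. In 13 the positions C2 and C6 are equivalent, so bromination can give only one monobromide; symmetry, not a directing effect, fixes the ring A pattern. Both forward reactions must tolerate the free aldehyde.

**12 from 7 and 8 (C3–C4 and O1–C2 of ring B).** Thermolysis of the dioxinone 7 releases the acylketene 9, which already holds C4, C5, C6 and the side chain. The ketene silyl acetal 8 supplies C3 and C2 by carbon attack on the ketene carbon, followed by lactonisation. This cut uses the dioxinone a second time and leaves the carbinol carbon untouched. The usual pyrone synthesis from a 6-(2-oxoalkyl)dioxinone would place the side chain on the wrong carbon. Capture must outrun acylketene dimerisation, so the unhindered commercial acetal 8 is used in excess.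

**7 from 6 (O–Si).** The carbinol is silylated so that it cannot add to the acylketene or to the dioxinone carbonyl. The ether stays until the last step and makes the intermediates lipophilic.

**6 from 3 and 4 (C1''–C2'').** The carbinol is the aldol product of the dienolate 3 and acetaldehyde 4, and the stereocentre is set here by the Lewis acid made from Ti(OiPr)4 and (R)-BINOL. This creates the only stereocentre catalytically from two achiral feedstocks, in a product whose ring is the electrophile for the pyrone. A chiral-pool carbinol would deliver the stereocentre but not the C4–C6 unit. The forward step must discriminate the faces of the smallest prochiral aldehyde and attack through the γ carbon.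

**3 from 1 (O–Si).** The dienolate 3 is made from the commercial dioxinone 1 by deprotonation to the lithium dienolate 2 and silylation.

## Roads not taken

Alternative 1: Ring B is cut at C4–C5 and O1–C2. In the forward step the malonyl dichloride 2-[[2-acetyl-3,4-bis(benzyloxy)-5-methoxyphenyl]methyl]propanedioyl dichloride A2 C-acylates the terminal carbon of the silyl enol ether (S)-tert-butyldimethyl[(4-(trimethylsilyloxy)pent-4-en-2-yl)oxy]silane A3, and the second acid chloride then acylates the enol oxygen. One operation thus closes the pyrone and gives 3-[[2-acetyl-3,4-bis(benzyloxy)-5-methoxyphenyl]methyl]-6-[(S)-2-(tert-butyldimethylsilyloxy)propyl]-4-hydroxypyran-2-one A1, and from A1 only hydrogenolysis and desilylation would remain.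
- Merits: it is the most convergent ring closure. The C3 substituent arrives in place, so no separate benzylation is needed, and few operations follow the union.
- Weak points: A2 has to carry an enolisable ortho-acetyl group and two benzyl ethers through malonate alkylation, hydrolysis and chlorination. Monosubstituted malonyl dichlorides lose HCl to ketenes easily. The acid released threatens the silyl ether. The route does not create the stereocentre, so A3 needs an enantiopure carbinol from elsewhere. The ring A regiochemistry of an unsymmetrical dibenzyl catechol remains unsolved.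
- Comparison: in convergence and in step count after the union this road is better. The chosen plan sets against it a catalytic origin of the stereocentre, a union under amine catalysis with no acid chloride, and a ring A pattern fixed by symmetry.

Alternative 2: The aryl–methylene bond C1'–C7 is cut. In the forward step the acetonide 1-(7-methoxy-2,2-dimethyl-1,3-benzodioxol-4-yl)ethanone A5 undergoes acetyl-directed ortho C–H metalation with [(C5Me5)RhCl2]2 and AgSbF6 (trivalent rhodium). The aryl–rhodium species adds to 3-methylidene-6-[(S)-2-(tert-butyldimethylsilyloxy)propyl]pyran-2,4-dione A7, which is released in the flask from the Mannich base 3-[(dimethylamino)methyl]-6-[(S)-2-(tert-butyldimethylsilyloxy)propyl]-4-hydroxypyran-2-one A6. The product is 3-[(4-acetyl-7-methoxy-2,2-dimethyl-1,3-benzodioxol-5-yl)methyl]-6-[(S)-2-(tert-butyldimethylsilyloxy)propyl]-4-hydroxypyran-2-one A4, and acid would take A4 to the target by removing the acetonide and the silyl ether.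
- Merits: the arene A5 already has the right oxygenation and the acetyl, which doubles as directing group. Its only ortho C–H is the right one. No halogenation and no late demethylation are needed, and the route is the shortest on paper.
- Weak points: the aryl ketone of A5 is a weak directing group. A7 is a short-lived, very electrophilic heterodiene that dimerises or recaptures the amine. The amine set free from A6 can bind the cationic rhodium centre. Addition of such rhodacycles to this kind of acceptor has no close precedent. The catechol acetonide of A4 needs strong acid at the end.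
- Comparison: this road is shorter and solves the ring A problem more directly. It depends on one untested C–C bond formation at the point of convergence, whereas every step of the chosen plan is of a known type.

Alternative 3: Ring A is cut at C1'–C6' and C2'–C3' and built by cycloaddition. In the forward step the ynone 4-benzyloxy-6-[(S)-2-benzyloxypropyl]-3-(4-oxopent-2-yn-1-yl)pyran-2-one A9 and the diene 2-benzyloxy-1,3-dimethoxy-1-(trimethylsilyloxy)buta-1,3-diene A10 combine in a [4+2] addition. The adduct aromatises by loss of methanol to give 3-[(2-acetyl-4-benzyloxy-3-hydroxy-5-methoxyphenyl)methyl]-4-benzyloxy-6-[(S)-2-benzyloxypropyl]pyran-2-one A8, and hydrogenolysis of the three benzyl ethers of A8 would end the route.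
- Merits: the polarity of the cycloaddition writes the whole ring A pattern. The acetyl lands next to the free phenol and the three oxygens are differentiated.
- Weak points: A10 is a tetra-oxygenated, hydrolytically fragile diene that needs its own synthesis. A9 is a skipped ynone whose CH2, flanked by pyrone and alkyne, isomerises easily to an allene, and its pyrone can itself take part in cycloadditions. Ring B and the stereocentre must be made first and carried through the longest sequence. The three benzyl ethers of A8 must be hydrogenolysed beside a ketone and a pyrone.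
- Comparison: this road controls ring A regiochemistry by design, where the chosen plan relies on the symmetry of a purchased arene and a directed demethylation. It costs many more steps to build a ring that can be bought.

Key step: step 2

Assumption: (R)-BINOL–Ti(OiPr)4 is taken to deliver the dienolate to the Re face of acetaldehyde, which corresponds to the (S) carbinol; if the first analysis of 6 shows the opposite sense, (S)-BINOL is used instead.

## Route

Step 1
Reactants: 1 2,2,6-trimethyl-4H-1,3-dioxin-4-one
Product: 3 2,2-dimethyl-6-methylene-4-(trimethylsilyloxy)-6H-1,3-dioxine, via lithium dienolate 2 (not isolated)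
Conditions: LiN(iPr)2, THF, −78 °C; TMSCl, −78 °C to rt; distillation
Reagents that add atoms: chlorotrimethylsilane, C[Si](C)(C)Cl
Why: Kinetic γ-deprotonation of the vinylogous ester gives lithium dienolate 2, which is silylated on oxygen; this is the standard preparation of dioxinone silyl dienolates.

Step 2
Reactants: 3 2,2-dimethyl-6-methylene-4-(trimethylsilyloxy)-6H-1,3-dioxine; 4 acetaldehyde
Product: 6 (S)-6-(2-hydroxypropyl)-2,2-dimethyl-4H-1,3-dioxin-4-one, via trimethylsilyl ether 5 (not isolated)
Conditions: Ti(OiPr)4 (10 mol %), (R)-BINOL (10 mol %), 4 Å MS, THF, −78 °C, excess freshly distilled 4; then 1 M HCl, THF, 0 °C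
Reagents that add atoms: none
Why: The titanium binaphtholate formed from Ti(OiPr)4 and (R)-BINOL (tetravalent titanium) binds acetaldehyde anti to its methyl group and screens one face of the carbonyl. Dienolate 3 attacks through its exocyclic CH2 in an open, extended transition state and forms C1''–C2''; the silyl group passes to the titanium aldolate, which releases silyl ether 5 and regenerates the Lewis acid, and dilute acid frees carbinol 6. The closest known reaction type is this very one, the catalytic enantioselective vinylogous Mukaiyama aldol addition of dioxinone-derived silyl dienolates to aldehydes under BINOL–titanium catalysis. No ring is formed. The new stereocentre C2'' is controlled by the ligand alone: attack on the Re face of acetaldehyde gives the (S) alcohol, and (R)-BINOL is expected to direct the nucleophile to that face. The step needs enantiofacial selectivity at an aldehyde whose substituents are only H and CH3, which is why low temperature and slow addition of 3 to an excess of aldehyde are specified. It also needs γ over α attack, which the substrate secures: the terminal CH2 is unhindered and carries the largest HOMO coefficient, while attack at C5 would break the conjugation of the ring. If the enantiomeric purity falls short, it is raised at this stage by lipase-catalysed acylation of the minor (R) alcohol.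

Step 3
Reactants: 6 (S)-6-(2-hydroxypropyl)-2,2-dimethyl-4H-1,3-dioxin-4-one
Product: 7 (S)-6-[2-(tert-butyldimethylsilyloxy)propyl]-2,2-dimethyl-4H-1,3-dioxin-4-one
Conditions: TBSCl, imidazole, DMF, 0 °C to rt
Reagents that add atoms: tert-butyldimethylsilyl chloride, CC(C)(C)[Si](C)(C)Cl
Why: Standard imidazole-promoted silylation of a secondary alcohol; the ether stops the hydroxyl from adding to the acylketene or to the dioxinone carbonyl in step 4, and no bond to the stereocentre is touched.

Step 4
Reactants: 7 (S)-6-[2-(tert-butyldimethylsilyloxy)propyl]-2,2-dimethyl-4H-1,3-dioxin-4-one; 8 1-(tert-butyldimethylsilyloxy)-1-methoxyethene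
Product: 12 (S)-6-[2-(tert-butyldimethylsilyloxy)propyl]-4-hydroxy-2H-pyran-2-one, via acylketene 9 (not isolated), via cycloadduct 10 (not isolated), via dioxo ester 11 (not isolated)
Conditions: 8 (3 equiv), PhMe, 110 °C, slow addition of 7; then 0.5 M HCl, THF, 0 °C; then DBU, PhMe, 80 °C; dilute acid work-up
Reagents that add atoms: none
Why: Retro-[4+2] loss of acetone gives acylketene 9, which is captured at its ketene carbon by the nucleophilic CH2 of 8, a formal hetero-Diels–Alder addition of an acylketene to an electron-rich alkene as known for vinyl ethers and ketene acetals. Dilute acid converges the silylated adduct 10 (or its open silyl-transfer isomer) to dioxo ester 11, and DBU closes the lactone by attack of the C5 enol oxygen on the ester, the standard cyclisation of 3,5-dioxo esters to 4-hydroxy-2-pyrones. Excess acetal and slow addition keep the acylketene dilute so that capture outruns dimerisation.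

Step 5
Reactants: 13 3,4,5-trimethoxybenzaldehyde
Product: 14 2-bromo-3,4,5-trimethoxybenzaldehyde
Conditions: NBS, CHCl3, 60 °C
Reagents that add atoms: N-bromosuccinimide, O=C1CCC(=O)N1Br
Why: Electrophilic aromatic bromination of the electron-rich ring; C2 and C6 are equivalent, so only one monobromide can form.

Step 6
Reactants: 14 2-bromo-3,4,5-trimethoxybenzaldehyde; 15 tributyl(1-ethoxyvinyl)stannane
Product: 17 2-acetyl-3,4,5-trimethoxybenzaldehyde, via enol ether 16 (not isolated)
Conditions: PdCl2(PPh3)2 (5 mol %), PhMe, 100 °C; then 1 M HCl, THF, rt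
Reagents that add atoms: water, O
Why: Kosugi–Migita–Stille coupling with an acetyl-anion equivalent (zerovalent palladium, formed in situ from the divalent palladium precatalyst, inserts into the aldehyde-activated C–Br bond), then acid hydrolysis of enol ether 16 to the methyl ketone; the aldehyde survives both operations.

Step 7
Reactants: 12 (S)-6-[2-(tert-butyldimethylsilyloxy)propyl]-4-hydroxy-2H-pyran-2-one; 17 2-acetyl-3,4,5-trimethoxybenzaldehyde
Product: 19 3-[(2-acetyl-3,4,5-trimethoxyphenyl)methyl]-6-[(S)-2-(tert-butyldimethylsilyloxy)propyl]-4-hydroxy-2H-pyran-2-one, via arylidene 18 (not isolated)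
Conditions: L-proline (20 mol %), diethyl 2,6-dimethyl-1,4-dihydropyridine-3,5-dicarboxylate (Hantzsch ester, 1.2 equiv), CH2Cl2, rt
Reagents that add atoms: none
Why: Three-component reductive alkylation: proline-catalysed Knoevenagel condensation of the pyrone C3 with the aldehyde gives arylidene 18, which is reduced at once by conjugate hydride transfer from the Hantzsch ester. This gives C-benzylation only; the aryl ketone is far less electrophilic than the aldehyde, and the silyl ether and stereocentre are inert.

Step 8
Reactants: 19 3-[(2-acetyl-3,4,5-trimethoxyphenyl)methyl]-6-[(S)-2-(tert-butyldimethylsilyloxy)propyl]-4-hydroxy-2H-pyran-2-one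
Product: 21 Penicanesin D, via silyl ether catechol 20 (not isolated)
Conditions: BCl3 (5 equiv), CH2Cl2, −78 °C to rt; then MeOH, rt
Reagents that add atoms: none
Why: Carbonyl-directed BCl3 demethylation: boron chelated by the acetyl oxygen cleaves the ortho methyl ether at C3', and the resulting aryloxyboron chloride, held next to the C4' methoxyl in a five-membered chelate, cleaves that ether as well. The C5' methoxyl lacks such assistance once boron is bound as the cyclic catechol borate. Quenching with methanol releases catechol 20 and generates HCl in methanol, which removes the secondary silyl ether without touching the stereocentre.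

## Compound list

1 | 2,2,6-trimethyl-4H-1,3-dioxin-4-one | CC1=CC(=O)OC(C)(C)O1 | starting material
2 | lithium 2,2-dimethyl-6-methylene-6H-1,3-dioxin-4-olate | [Li+].C=C1C=C([O-])OC(C)(C)O1 | intermediate
3 | 2,2-dimethyl-6-methylene-4-(trimethylsilyloxy)-6H-1,3-dioxine | C=C1C=C(O[Si](C)(C)C)OC(C)(C)O1 | intermediate
4 | acetaldehyde | CC=O | starting material
5 | (S)-2,2-dimethyl-6-[2-(trimethylsilyloxy)propyl]-4H-1,3-dioxin-4-one | C[C@H](O[Si](C)(C)C)CC1=CC(=O)OC(C)(C)O1 | intermediate
6 | (S)-6-(2-hydroxypropyl)-2,2-dimethyl-4H-1,3-dioxin-4-one | C[C@H](O)CC1=CC(=O)OC(C)(C)O1 | intermediate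
7 | (S)-6-[2-(tert-butyldimethylsilyloxy)propyl]-2,2-dimethyl-4H-1,3-dioxin-4-one | C[C@H](O[Si](C)(C)C(C)(C)C)CC1=CC(=O)OC(C)(C)O1 | intermediate
8 | 1-(tert-butyldimethylsilyloxy)-1-methoxyethene | C=C(OC)O[Si](C)(C)C(C)(C)C | starting material
9 | (S)-5-(tert-butyldimethylsilyloxy)-3-oxohex-1-en-1-one (acylketene) | O=C=CC(=O)C[C@H](C)O[Si](C)(C)C(C)(C)C | intermediate
10 | 2-methoxy-2-(tert-butyldimethylsilyloxy)-6-[(S)-2-(tert-butyldimethylsilyloxy)propyl]-2,3-dihydro-4H-pyran-4-one (mixture at C2) | COC1(O[Si](C)(C)C(C)(C)C)CC(=O)C=C(C[C@H](C)O[Si](C)(C)C(C)(C)C)O1 | intermediate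
11 | methyl (S)-7-(tert-butyldimethylsilyloxy)-3,5-dioxooctanoate | COC(=O)CC(=O)CC(=O)C[C@H](C)O[Si](C)(C)C(C)(C)C | intermediate
12 | (S)-6-[2-(tert-butyldimethylsilyloxy)propyl]-4-hydroxy-2H-pyran-2-one | C[C@H](O[Si](C)(C)C(C)(C)C)Cc1cc(O)cc(=O)o1 | intermediate
13 | 3,4,5-trimethoxybenzaldehyde | COc1cc(C=O)cc(OC)c1OC | starting material
14 | 2-bromo-3,4,5-trimethoxybenzaldehyde | COc1cc(C=O)c(Br)c(OC)c1OC | intermediate
15 | tributyl(1-ethoxyvinyl)stannane | CCCC[Sn](CCCC)(CCCC)C(=C)OCC | starting material
16 | 2-(1-ethoxyvinyl)-3,4,5-trimethoxybenzaldehyde | CCOC(=C)c1c(C=O)cc(OC)c(OC)c1OC | intermediate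
17 | 2-acetyl-3,4,5-trimethoxybenzaldehyde | COc1cc(C=O)c(C(C)=O)c(OC)c1OC | intermediate
18 | 3-[(2-acetyl-3,4,5-trimethoxyphenyl)methylidene]-6-[(S)-2-(tert-butyldimethylsilyloxy)propyl]pyran-2,4-dione | COc1cc(C=C2C(=O)C=C(C[C@H](C)O[Si](C)(C)C(C)(C)C)OC2=O)c(C(C)=O)c(OC)c1OC | intermediate
19 | 3-[(2-acetyl-3,4,5-trimethoxyphenyl)methyl]-6-[(S)-2-(tert-butyldimethylsilyloxy)propyl]-4-hydroxy-2H-pyran-2-one | COc1cc(Cc2c(O)cc(C[C@H](C)O[Si](C)(C)C(C)(C)C)oc2=O)c(C(C)=O)c(OC)c1OC | intermediate
20 | 3-[(2-acetyl-3,4-dihydroxy-5-methoxyphenyl)methyl]-6-[(S)-2-(tert-butyldimethylsilyloxy)propyl]-4-hydroxy-2H-pyran-2-one | COc1cc(Cc2c(O)cc(C[C@H](C)O[Si](C)(C)C(C)(C)C)oc2=O)c(C(C)=O)c(O)c1O | intermediate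
21 | Penicanesin D, 3-[(2-acetyl-3,4-dihydroxy-5-methoxyphenyl)methyl]-4-hydroxy-6-[(S)-2-hydroxypropyl]-2H-pyran-2-one | COc1cc(Cc2c(O)cc(C[C@H](C)O)oc2=O)c(C(C)=O)c(O)c1O | target

## Step count and risks

Total: 8 steps. Longest linear sequence: 6 steps (steps 1, 2, 3, 4, 7, 8); steps 5 and 6 form the two-step ring A branch.

**Step 2 (key step).** The most likely failure is poor facial discrimination of acetaldehyde, whose two carbonyl substituents differ only as H and CH3. Self-condensation of the aldehyde and slow silyl transfer, which lets an uncatalysed silicon-mediated pathway compete, would also erode the result. The sense of induction is an assumption until measured. Fallback, from 3 and 4 back to 6: the aldol addition is run without a chiral ligand (BF3·OEt2, CH2Cl2, −78 °C) to give racemic 6-(2-hydroxypropyl)-2,2-dimethyl-4H-1,3-dioxin-4-one F1. This is resolved with Candida antarctica lipase B and vinyl acetate. The enzyme should acylate the (R) alcohol, as it does for methyl carbinols, giving (R)-1-(2,2-dimethyl-4-oxo-4H-1,3-dioxin-6-yl)propan-2-yl acetate F2 and leaving the (S) alcohol 6, which is separated and carried on.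

**Step 4.** Acylketene dimerisation may outrun capture by the acetal. The acetal may suffer thermal O-to-C silyl migration. The cycloadduct may lose silanol instead of being hydrolysed, which would divert material into a 2-methoxy-4-pyranone that cannot lactonise. Fallback, from 7 back to 12, by a different ring construction: 7 is heated in wet dioxane, so that the acylketene is trapped by water as (S)-5-(tert-butyldimethylsilyloxy)-3-oxohexanoic acid F3, which decarboxylates to (S)-4-(tert-butyldimethylsilyloxy)pentan-2-one F4. Kinetic deprotonation at the methyl group (LiN(iPr)2, THF, −78 °C) gives lithium (S)-4-(tert-butyldimethylsilyloxy)pent-1-en-2-olate F5, which is silylated with TMSCl to (S)-tert-butyldimethyl[(4-(trimethylsilyloxy)pent-4-en-2-yl)oxy]silane F6. Treatment of F6 with malonyl dichloride (Et2O, −78 °C to rt) gives 12 by C-acylation followed by O-acylation, a known pyrone synthesis.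

**Step 8.** Possible failures are over-demethylation at C5' with excess Lewis acid, incomplete cleavage of the second ether, and acid-induced dehydration of the carbinol during the methanolic quench. Fallback, from 17 back to 21, with the demethylation moved to the simple arene: 17 is treated with BCl3 (CH2Cl2, −78 °C to rt, aqueous work-up) to give 2-acetyl-3,4-dihydroxy-5-methoxybenzaldehyde F7. Reductive alkylation of 12 with F7 under the conditions of step 7 passes through 3-[(2-acetyl-3,4-dihydroxy-5-methoxyphenyl)methylidene]-6-[(S)-2-(tert-butyldimethylsilyloxy)propyl]pyran-2,4-dione F8 and gives 20, which is desilylated with HF·pyridine in THF to 21.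

**Step 7.** The ortho-acetyl methyl group may close onto the aldehyde or onto the arylidene (intramolecular aldol or Michael addition to indanone-type products) under amine catalysis. A second pyrone may add to the arylidene before hydride transfer. Fallback, from 12 and 14 back to 19, with the acetyl introduced after the union: reductive alkylation of 12 with the bromo aldehyde 14 passes through 3-[(2-bromo-3,4,5-trimethoxyphenyl)methylidene]-6-[(S)-2-(tert-butyldimethylsilyloxy)propyl]pyran-2,4-dione F9 and gives 3-[(2-bromo-3,4,5-trimethoxyphenyl)methyl]-6-[(S)-2-(tert-butyldimethylsilyloxy)propyl]-4-hydroxy-2H-pyran-2-one F10. Stille coupling of F10 with 15 (PdCl2(PPh3)2, PhMe, 100 °C) gives 3-[[2-(1-ethoxyvinyl)-3,4,5-trimethoxyphenyl]methyl]-6-[(S)-2-(tert-butyldimethylsilyloxy)propyl]-4-hydroxy-2H-pyran-2-one F11, which dilute HCl hydrolyses to 19.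

## Further compounds

F1 | step 2 | 6-(2-hydroxypropyl)-2,2-dimethyl-4H-1,3-dioxin-4-one (racemic) | CC(O)CC1=CC(=O)OC(C)(C)O1
F2 | step 2 | (R)-1-(2,2-dimethyl-4-oxo-4H-1,3-dioxin-6-yl)propan-2-yl acetate | C[C@@H](OC(C)=O)CC1=CC(=O)OC(C)(C)O1
F3 | step 4 | (S)-5-(tert-butyldimethylsilyloxy)-3-oxohexanoic acid | OC(=O)CC(=O)C[C@H](C)O[Si](C)(C)C(C)(C)C
F4 | step 4 | (S)-4-(tert-butyldimethylsilyloxy)pentan-2-one | CC(=O)C[C@H](C)O[Si](C)(C)C(C)(C)C
F5 | step 4 | lithium (S)-4-(tert-butyldimethylsilyloxy)pent-1-en-2-olate | [Li+].C=C([O-])C[C@H](C)O[Si](C)(C)C(C)(C)C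
F6 | step 4 | (S)-tert-butyldimethyl[(4-(trimethylsilyloxy)pent-4-en-2-yl)oxy]silane | C=C(O[Si](C)(C)C)C[C@H](C)O[Si](C)(C)C(C)(C)C
F7 | step 8 | 2-acetyl-3,4-dihydroxy-5-methoxybenzaldehyde | COc1cc(C=O)c(C(C)=O)c(O)c1O
F8 | step 8 | 3-[(2-acetyl-3,4-dihydroxy-5-methoxyphenyl)methylidene]-6-[(S)-2-(tert-butyldimethylsilyloxy)propyl]pyran-2,4-dione | COc1cc(C=C2C(=O)C=C(C[C@H](C)O[Si](C)(C)C(C)(C)C)OC2=O)c(C(C)=O)c(O)c1O
F9 | step 7 | 3-[(2-bromo-3,4,5-trimethoxyphenyl)methylidene]-6-[(S)-2-(tert-butyldimethylsilyloxy)propyl]pyran-2,4-dione | COc1cc(C=C2C(=O)C=C(C[C@H](C)O[Si](C)(C)C(C)(C)C)OC2=O)c(Br)c(OC)c1OC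
F10 | step 7 | 3-[(2-bromo-3,4,5-trimethoxyphenyl)methyl]-6-[(S)-2-(tert-butyldimethylsilyloxy)propyl]-4-hydroxy-2H-pyran-2-one | COc1cc(Cc2c(O)cc(C[C@H](C)O[Si](C)(C)C(C)(C)C)oc2=O)c(Br)c(OC)c1OC
F11 | step 7 | 3-[[2-(1-ethoxyvinyl)-3,4,5-trimethoxyphenyl]methyl]-6-[(S)-2-(tert-butyldimethylsilyloxy)propyl]-4-hydroxy-2H-pyran-2-one | CCOC(=C)c1c(Cc2c(O)cc(C[C@H](C)O[Si](C)(C)C(C)(C)C)oc2=O)cc(OC)c(OC)c1OC
A1 | alternative 1 | 3-[[2-acetyl-3,4-bis(benzyloxy)-5-methoxyphenyl]methyl]-6-[(S)-2-(tert-butyldimethylsilyloxy)propyl]-4-hydroxypyran-2-one | COc1cc(Cc2c(O)cc(C[C@H](C)O[Si](C)(C)C(C)(C)C)oc2=O)c(C(C)=O)c(OCc2ccccc2)c1OCc1ccccc1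
A2 | alternative 1 | 2-[[2-acetyl-3,4-bis(benzyloxy)-5-methoxyphenyl]methyl]propanedioyl dichloride | COc1cc(CC(C(=O)Cl)C(=O)Cl)c(C(C)=O)c(OCc2ccccc2)c1OCc1ccccc1
A3 | alternative 1 | (S)-tert-butyldimethyl[(4-(trimethylsilyloxy)pent-4-en-2-yl)oxy]silane | C=C(O[Si](C)(C)C)C[C@H](C)O[Si](C)(C)C(C)(C)C
A4 | alternative 2 | 3-[(4-acetyl-7-methoxy-2,2-dimethyl-1,3-benzodioxol-5-yl)methyl]-6-[(S)-2-(tert-butyldimethylsilyloxy)propyl]-4-hydroxypyran-2-one | COc1cc(Cc2c(O)cc(C[C@H](C)O[Si](C)(C)C(C)(C)C)oc2=O)c(C(C)=O)c2OC(C)(C)Oc12
A5 | alternative 2 | 1-(7-methoxy-2,2-dimethyl-1,3-benzodioxol-4-yl)ethanone | COc1ccc(C(C)=O)c2OC(C)(C)Oc12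
A6 | alternative 2 | 3-[(dimethylamino)methyl]-6-[(S)-2-(tert-butyldimethylsilyloxy)propyl]-4-hydroxypyran-2-one | CN(C)Cc1c(O)cc(C[C@H](C)O[Si](C)(C)C(C)(C)C)oc1=O
A7 | alternative 2 | 3-methylidene-6-[(S)-2-(tert-butyldimethylsilyloxy)propyl]pyran-2,4-dione | C=C1C(=O)C=C(C[C@H](C)O[Si](C)(C)C(C)(C)C)OC1=O
A8 | alternative 3 | 3-[(2-acetyl-4-benzyloxy-3-hydroxy-5-methoxyphenyl)methyl]-4-benzyloxy-6-[(S)-2-benzyloxypropyl]pyran-2-one | COc1cc(Cc2c(OCc3ccccc3)cc(C[C@H](C)OCc3ccccc3)oc2=O)c(C(C)=O)c(O)c1OCc1ccccc1
A9 | alternative 3 | 4-benzyloxy-6-[(S)-2-benzyloxypropyl]-3-(4-oxopent-2-yn-1-yl)pyran-2-one | CC(=O)C#CCc1c(OCc2ccccc2)cc(C[C@H](C)OCc2ccccc2)oc1=O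
A10 | alternative 3 | 2-benzyloxy-1,3-dimethoxy-1-(trimethylsilyloxy)buta-1,3-diene | C=C(OC)C(OCc1ccccc1)=C(OC)O[Si](C)(C)C
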